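**Retrosynthetic overview**

- The route rests on ring A. O1 on C8a and the methoxy oxygen on C6 are para to each other, the C7 and C8 methoxy groups lie between them, and C5–H and the C4a acyl carbon complete the ring. This is the 4-alkoxyphenol pattern that a chromium alkenylcarbene, CO and an alkyne assemble.
- Last disconnections: the ring B benzyl ether, then O1–C2 (6-endo addition of the C8a hydroxyl to an aryl ynone), which opens ring C.
- Key disconnection: ring A is cut at C6–C5, C4a–C8a and C8a–C8 into the (Z)-1,2-dimethoxyvinyl(methoxy)carbene complex of Cr(CO)5 and the terminal alkyne of a ring B diynone.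
- The diynone comes from 3-hydroxy-4,5-dimethoxybenzaldehyde (benzylation, alkyne homologation, formylation, ethynyl addition, oxidation). The carbene comes from (Z)-1,2-dimethoxyethene, t-BuLi, Cr(CO)6 and Me3OBF4.
- Ring order: ring B is bought, ring A is made by benzannulation, ring C by cyclisation.

Key step: step 8

Assumption: (Z)-1,2-dimethoxyethene and 3-hydroxy-4,5-dimethoxybenzaldehyde are taken as purchasable; the enol ether geometry only fixes the side on which the β-methoxy group sits in the carbene complex, not the constitution of ring A.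

**Route**

Step 1
Reactants: 1 3-hydroxy-4,5-dimethoxybenzaldehyde
Product: 2 3-(benzyloxy)-4,5-dimethoxybenzaldehyde
Conditions: BnBr, K2CO3, DMF, rt
Reagents that add atoms: benzyl bromide, BrCc1ccccc1
Why: Williamson ether synthesis on the only acidic OH should give the benzyl ether, which survives organolithium, Grignard, MnO2 and carbene chemistry and is removed last by hydrogenolysis.

Step 2
Reactants: 2 3-(benzyloxy)-4,5-dimethoxybenzaldehyde
Product: 3 1-(benzyloxy)-5-ethynyl-2,3-dimethoxybenzene
Conditions: dimethyl (1-diazo-2-oxopropyl)phosphonate, K2CO3, MeOH, 0 °C to rt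
Reagents that add atoms: dimethyl (1-diazo-2-oxopropyl)phosphonate, COP(=O)(OC)C(=[N+]=[N-])C(C)=O
Why: Ohira–Bestmann (Seyferth–Gilbert) homologation should convert the aryl aldehyde in one operation into the terminal alkyne whose two carbons become C2 and C3.

Step 3
Reactants: 3 1-(benzyloxy)-5-ethynyl-2,3-dimethoxybenzene
Product: 6 3-[3-(benzyloxy)-4,5-dimethoxyphenyl]prop-2-ynal, via lithium acetylide 4 (not isolated), via lithium hemiaminolate 5 (not isolated)
Conditions: n-BuLi, THF, −78 °C; DMF, −78 to 0 °C; reverse quench into cold 10% aq KH2PO4/MTBE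
Reagents that add atoms: N,N-dimethylformamide, CN(C)C=O
Why: Formylation of a lithium acetylide with DMF should give the arylpropynal, because the tetrahedral adduct is stable until the buffered reverse quench and the freed dimethylamine is protonated before it can add to the ynal.

Step 4
Reactants: 6 3-[3-(benzyloxy)-4,5-dimethoxyphenyl]prop-2-ynal
Product: 7 1-[3-(benzyloxy)-4,5-dimethoxyphenyl]penta-1,4-diyn-3-ol (racemic)
Conditions: HC≡CMgBr, THF, −78 to 0 °C; sat. aq NH4Cl
Reagents that add atoms: ethynylmagnesium bromide, C#C[Mg]Br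
Why: Grignard 1,2-addition to the ynal should install the terminal alkyne (future C5 and C4a); the carbinol centre is formed racemic and is removed by oxidation in the next step.

Step 5
Reactants: 7 1-[3-(benzyloxy)-4,5-dimethoxyphenyl]penta-1,4-diyn-3-ol
Product: 8 1-[3-(benzyloxy)-4,5-dimethoxyphenyl]penta-1,4-diyn-3-one
Conditions: activated MnO2 (excess), CH2Cl2, rt; filtration through Celite, used at once
Reagents that add atoms: none
Why: MnO2 oxidation of a doubly propargylic alcohol is neutral and heterogeneous, so the base-sensitive terminal diynone should be obtained by filtration alone.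

Step 6
Reactants: 9 (Z)-1,2-dimethoxyethene; 10 chromium hexacarbonyl Cr(CO)6
Product: 12 lithium [(Z)-2,3-dimethoxyacryloyl]pentacarbonylchromate, via (Z)-1,2-dimethoxyvinyllithium 11 (not isolated)
Conditions: t-BuLi, THF, −78 to −50 °C; cannulation into Cr(CO)6, THF, −78 to 0 °C; solvent removed, crude salt used directly
Reagents that add atoms: tert-butyllithium, [Li]C(C)(C)C
Why: α-Lithiation of an enol ether with retention of geometry, then addition of the vinyllithium to a CO ligand (Fischer carbene synthesis), should give the acylchromate; the low temperature holds back anti elimination of LiOMe from the anion.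

Step 7
Reactants: 12 lithium [(Z)-2,3-dimethoxyacryloyl]pentacarbonylchromate
Product: 13 pentacarbonyl[(Z)-1,2-dimethoxyvinyl(methoxy)carbene]chromium
Conditions: Me3OBF4, CH2Cl2/H2O, 0 °C; quick silica filtration under argon, stored cold in the dark
Reagents that add atoms: trimethyloxonium tetrafluoroborate, C[O+](C)C.F[B-](F)(F)F
Why: O-Alkylation of the acylmetalate with a hard methylating agent is the second half of the Fischer carbene synthesis and should give the methoxycarbene complex with the vinyl geometry unchanged.

Step 8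
Reactants: 13 pentacarbonyl[(Z)-1,2-dimethoxyvinyl(methoxy)carbene]chromium; 8 1-[3-(benzyloxy)-4,5-dimethoxyphenyl]penta-1,4-diyn-3-one
Product: 15 3-[3-(benzyloxy)-4,5-dimethoxyphenyl]-1-(2-hydroxy-3,4,5-trimethoxyphenyl)prop-2-yn-1-one, via tricarbonylchromium arene complex 14 (not isolated)
Conditions: 13 (1.3 equiv), THF (0.05 M), 50 °C, argon, slow addition of 8; then air, daylight, Et2O, rt; silica filtration
Reagents that add atoms: none
Why: Proposed new method: heating releases one CO from 13, the terminal C≡C of 8 inserts into the Cr=C bond with its CH carbon joined to the carbene carbon (C6–C5), CO insertion at the new acyl-substituted carbene carbon gives an η4-vinylketene (C4a–C8a), and 6π electrocyclisation of this dienylketene onto the methoxy-bearing vinyl CH (C8a–C8) followed by enolisation closes ring A as the Cr(CO)3-bound phenol 14, whose hydroxyl is O1. The closest known reaction type is the Dötz benzannulation of alkenyl(methoxy)carbene complexes of zerovalent chromium with terminal alkynes, which has not been shown for a 1,2-dialkoxyvinyl carbene or for a cross-conjugated diynone. Ring A is the only ring closed, by electrocyclic closure of the metal-bound dienylketene, and no stereocentre is formed. The step needs the acyl-bearing alkyne carbon ortho to the new hydroxyl and an untouched aryl alkyne; both follow from the steric rule that the unsubstituted alkyne terminus bonds to the carbene carbon and from the much slower insertion of disubstituted alkynes, helped by slow addition of 8 to a small excess of 13. The β-methoxy group of 13 is trans to the carbene carbon and cannot chelate chromium after CO loss, so the vacant site stays open for the alkyne. Air and light free 15 from Cr(CO)3 without the quinone formation that (NH4)2Ce(NO3)6 would cause, and the new OH is held by a hydrogen bond to the C4 carbonyl until step 9.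

Step 9
Reactants: 15 3-[3-(benzyloxy)-4,5-dimethoxyphenyl]-1-(2-hydroxy-3,4,5-trimethoxyphenyl)prop-2-yn-1-one
Product: 16 2-[3-(benzyloxy)-4,5-dimethoxyphenyl]-6,7,8-trimethoxy-4H-chromen-4-one
Conditions: DMAP (20 mol %), DMF, rt to 40 °C
Reagents that add atoms: none
Why: Nucleophile-catalysed oxa-Michael cyclisation of an o-hydroxyaryl ynone should close ring C in the 6-endo mode only, because DMAP first adds to the β-carbon and the phenoxide then displaces it at that same carbon, which leaves no path to the 5-exo aurone.

Step 10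
Reactants: 16 2-[3-(benzyloxy)-4,5-dimethoxyphenyl]-6,7,8-trimethoxy-4H-chromen-4-one
Product: 17 2-(3-hydroxy-4,5-dimethoxyphenyl)-6,7,8-trimethoxy-4H-chromen-4-one (CNP0265341.0)
Conditions: H2 (1 atm), 10% Pd/C, EtOAc/MeOH, rt, stopped at full conversion
Reagents that add atoms: none
Why: Catalytic hydrogenolysis of a benzyl aryl ether should free the ring B hydroxyl, while the C2=C3 bond of the 4-pyranone ring is not reduced under these mild conditions.

**Compound list**

1 | 3-hydroxy-4,5-dimethoxybenzaldehyde | COc1cc(C=O)cc(O)c1OC | starting material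
2 | 3-(benzyloxy)-4,5-dimethoxybenzaldehyde | COc1cc(C=O)cc(OCc2ccccc2)c1OC | intermediate
3 | 1-(benzyloxy)-5-ethynyl-2,3-dimethoxybenzene | C#Cc1cc(OC)c(OC)c(OCc2ccccc2)c1 | intermediate
4 | lithium [3-(benzyloxy)-4,5-dimethoxyphenyl]acetylide | [Li]C#Cc1cc(OC)c(OC)c(OCc2ccccc2)c1 | intermediate (not isolated)
5 | lithium 3-[3-(benzyloxy)-4,5-dimethoxyphenyl]-1-(dimethylamino)prop-2-yn-1-olate (racemic) | [Li]OC(N(C)C)C#Cc1cc(OC)c(OC)c(OCc2ccccc2)c1 | intermediate (not isolated)
6 | 3-[3-(benzyloxy)-4,5-dimethoxyphenyl]prop-2-ynal | O=CC#Cc1cc(OC)c(OC)c(OCc2ccccc2)c1 | intermediate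
7 | 1-[3-(benzyloxy)-4,5-dimethoxyphenyl]penta-1,4-diyn-3-ol (racemic) | C#CC(O)C#Cc1cc(OC)c(OC)c(OCc2ccccc2)c1 | intermediate
8 | 1-[3-(benzyloxy)-4,5-dimethoxyphenyl]penta-1,4-diyn-3-one | C#CC(=O)C#Cc1cc(OC)c(OC)c(OCc2ccccc2)c1 | intermediate
9 | (Z)-1,2-dimethoxyethene | CO/C=C\OC | starting material
10 | chromium hexacarbonyl Cr(CO)6 | [C-]#[O+].[C-]#[O+].[C-]#[O+].[C-]#[O+].[C-]#[O+].[C-]#[O+].[Cr] | starting material
11 | (Z)-1,2-dimethoxyvinyllithium | [Li]/C(OC)=C/OC | intermediate (not isolated)
12 | lithium [(Z)-2,3-dimethoxyacryloyl]pentacarbonylchromate | [Li+].[O-]C(=[Cr](=C=O)(=C=O)(=C=O)(=C=O)=C=O)/C(OC)=C/OC | intermediate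
13 | pentacarbonyl[(Z)-1,2-dimethoxyvinyl(methoxy)carbene]chromium | COC(=[Cr](=C=O)(=C=O)(=C=O)(=C=O)=C=O)/C(OC)=C/OC | intermediate
14 | tricarbonyl{η6-(ring A)-3-[3-(benzyloxy)-4,5-dimethoxyphenyl]-1-(2-hydroxy-3,4,5-trimethoxyphenyl)prop-2-yn-1-one}chromium, written as arene plus Cr(CO)3 | COc1cc(C(=O)C#Cc2cc(OC)c(OC)c(OCc3ccccc3)c2)c(O)c(OC)c1OC.[C-]#[O+].[C-]#[O+].[C-]#[O+].[Cr] | intermediate (not isolated)
15 | 3-[3-(benzyloxy)-4,5-dimethoxyphenyl]-1-(2-hydroxy-3,4,5-trimethoxyphenyl)prop-2-yn-1-one | COc1cc(C(=O)C#Cc2cc(OC)c(OC)c(OCc3ccccc3)c2)c(O)c(OC)c1OC | intermediate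
16 | 2-[3-(benzyloxy)-4,5-dimethoxyphenyl]-6,7,8-trimethoxy-4H-chromen-4-one | COc1cc(-c2cc(=O)c3cc(OC)c(OC)c(OC)c3o2)cc(OCc2ccccc2)c1OC | intermediate
17 | 2-(3-hydroxy-4,5-dimethoxyphenyl)-6,7,8-trimethoxy-4H-chromen-4-one | COc1cc(-c2cc(=O)c3cc(OC)c(OC)c(OC)c3o2)cc(O)c1OC | target

**Step count**

Total: 10 steps. Longest linear sequence: 8 steps (steps 1, 2, 3, 4, 5, 8, 9, 10); the carbene branch (steps 6 and 7) joins at step 8.

**Steps most likely to fail**

1. Step 8 (benzannulation). Several processes could take over:
   - The electron-rich trialkoxy carbene may lose CO slowly.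
   - The vinylcarbene intermediate may close without CO insertion to a five-membered ring.
   - The ketone oxygen may trap the vinylketene.
   - The terminal ynone may polymerise or take up a second carbene before annulation is complete.

   Fallback by known chemistry: it sets out from aldehyde 2 and comes back at flavone 16. Claisen–Schmidt condensation of 2 with purchased 1-(2-hydroxy-3,4,5-trimethoxyphenyl)ethanone F1 (KOH, EtOH, rt) should give the 2'-hydroxychalcone (E)-3-[3-(benzyloxy)-4,5-dimethoxyphenyl]-1-(2-hydroxy-3,4,5-trimethoxyphenyl)prop-2-en-1-one F2. Oxidative cyclisation of F2 with catalytic I2 in DMSO at 120 °C should then give 16, which is debenzylated as in step 10.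

2. Step 6 (carbene precursor). Anti elimination of LiOMe from the vinyllithium, whose lithium is trans to the β-methoxy group, may outrun addition to Cr(CO)6, or the lithiation may be incomplete.

   Fallback avoiding the vinyllithium: it sets out from Cr(CO)6 10 and comes back at carbene 13.
   - Methyl methoxyacetate F3 is formylated (methyl formate, NaOMe, Et2O) to sodium 2,3-dimethoxy-3-oxoprop-1-en-1-olate F4.
   - O-Methylation with dimethyl sulfate gives methyl (Z)-2,3-dimethoxyacrylate F5.
   - Hydrolysis (LiOH, THF/H2O; then HCl) gives (Z)-2,3-dimethoxyacrylic acid F6.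
   - Oxalyl chloride with catalytic DMF gives (Z)-2,3-dimethoxyacryloyl chloride F7.
   - Separately, 10 is reduced with sodium naphthalenide NaC10H8 in THF to disodium pentacarbonylchromate Na2Cr(CO)5 F8.
   - F8 is acylated by F7 at −78 °C to sodium [(Z)-2,3-dimethoxyacryloyl]pentacarbonylchromate F9, and Me3OBF4 then gives 13.

3. Step 9 (ring C closure). Closure in the 5-exo mode to the aurone, or DMAP-induced oligomerisation of the ynone, may compete with the 6-endo path.

   Fallback in two stages: it sets out from ynone 15 and comes back at flavone 16. Diethylamine in EtOH at rt should add to the ynone and give the isolable enaminone (E)-3-[3-(benzyloxy)-4,5-dimethoxyphenyl]-3-(diethylamino)-1-(2-hydroxy-3,4,5-trimethoxyphenyl)prop-2-en-1-one F10. Warming F10 in EtOH with a little AcOH should then close ring C by addition of the phenol to the amine-bearing carbon and loss of the amine, which fixes C2 as the only electrophilic site.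

**Further compounds**

F1 | step 8 | 1-(2-hydroxy-3,4,5-trimethoxyphenyl)ethanone | CC(=O)c1cc(OC)c(OC)c(OC)c1O
F2 | step 8 | (E)-3-[3-(benzyloxy)-4,5-dimethoxyphenyl]-1-(2-hydroxy-3,4,5-trimethoxyphenyl)prop-2-en-1-one | COc1cc(C(=O)/C=C/c2cc(OC)c(OC)c(OCc3ccccc3)c2)c(O)c(OC)c1OC
F3 | step 6 | methyl methoxyacetate | COCC(=O)OC
F4 | step 6 | sodium 2,3-dimethoxy-3-oxoprop-1-en-1-olate (configurationally labile enolate) | [Na+].[O-]C=C(OC)C(=O)OC
F5 | step 6 | methyl (Z)-2,3-dimethoxyacrylate | CO/C=C(\OC)C(=O)OC
F6 | step 6 | (Z)-2,3-dimethoxyacrylic acid | CO/C=C(\OC)C(=O)O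
F7 | step 6 | (Z)-2,3-dimethoxyacryloyl chloride | CO/C=C(\OC)C(=O)Cl
F8 | step 6 | disodium pentacarbonylchromate Na2Cr(CO)5 | [Na+].[Na+].[C-]#[O+].[C-]#[O+].[C-]#[O+].[C-]#[O+].[C-]#[O+].[Cr-2]
F9 | step 6 | sodium [(Z)-2,3-dimethoxyacryloyl]pentacarbonylchromate | [Na+].[O-]C(=[Cr](=C=O)(=C=O)(=C=O)(=C=O)=C=O)/C(OC)=C/OC
F10 | step 9 | (E)-3-[3-(benzyloxy)-4,5-dimethoxyphenyl]-3-(diethylamino)-1-(2-hydroxy-3,4,5-trimethoxyphenyl)prop-2-en-1-one | CCN(CC)/C(=C/C(=O)c1cc(OC)c(OC)c(OC)c1O)c1cc(OC)c(OC)c(OCc2ccccc2)c1
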